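Isodunnianol is cut at its three aryl–CH2 bonds, so the oxygenated triaryl core is built first and the three allyl groups arrive together at the end. The key step exploits that every allyl-bearing carbon is para to an oxygen: C4 of phenoxy ring A (para to the ether oxygen), C4 of central ring B (para to the C1 hydroxyl) and C5' of ring C (para to the C2' hydroxyl), exactly where phenol bromination places halogen. A threefold Suzuki–Miyaura coupling of allylboronic acid pinacol ester with tribromide 9, which carries bromine at these three carbons and both phenols as methoxymethyl ethers, forms all three bonds in one operation; acid then frees the phenols.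

Key step: step 6

Remark on numbering: in the paragraph above ring B is numbered as a phenol (C1 OH, C2 O-aryl, C4 allyl, C6 aryl); the compound names below use biphenyl numbering, in which that allyl-bearing carbon is C5.

Remark on the chemistry: all compounds are achiral, with no stereocentre and no configurationally stable biaryl axis. Boronate 10 is used in excess (about 1.5 to 2 equivalents per C–Br bond), although three equivalents are consumed.

Step 1
Reactants: 1 2-bromo-6-fluorobenzaldehyde; 2 2-(methoxymethoxy)phenylboronic acid
Product: 3 3-fluoro-2'-(methoxymethoxy)-[1,1'-biphenyl]-2-carbaldehyde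
Conditions: Pd(PPh3)4 (3 mol %), Na2CO3 (2 M aq.), DME, 85 °C
Reagents that add atoms: none
Why: Suzuki–Miyaura biaryl coupling, in which the C–Br bond ortho to the formyl group adds readily to zerovalent palladium while the C–F bond, the aldehyde and the base-stable methoxymethyl ether are left alone.

Step 2
Reactants: 3 3-fluoro-2'-(methoxymethoxy)-[1,1'-biphenyl]-2-carbaldehyde; 4 4-bromophenol
Product: 5 3-(4-bromophenoxy)-2'-(methoxymethoxy)-[1,1'-biphenyl]-2-carbaldehyde
Conditions: K2CO3, DMA, 110 °C
Reagents that add atoms: none
Why: Nucleophilic aromatic substitution (SNAr) of the fluoride by the phenoxide of 4, with the ortho formyl group stabilising the Meisenheimer adduct and the aryl bromide of 4 inert in the absence of a transition metal.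

Step 3
Reactants: 5 3-(4-bromophenoxy)-2'-(methoxymethoxy)-[1,1'-biphenyl]-2-carbaldehyde
Product: 7 3-(4-bromophenoxy)-[1,1'-biphenyl]-2,2'-diol, via aryl formate 6 (not isolated)
Conditions: mCPBA (1.5 equiv), CH2Cl2, 0 °C to rt; wash with aq. Na2S2O3 and NaHCO3; then HCl (3 M in MeOH), 45 °C
Reagents that add atoms: 3-chloroperoxybenzoic acid (mCPBA), O=C(OO)c1cccc(Cl)c1
Why: Dakin-type Baeyer–Villiger oxidation in which the ring B aryl group, made electron-rich by its ortho aryloxy substituent, migrates to oxygen to give formate 6, after which acidic methanolysis should cleave the formate and the methoxymethyl acetal in the same flask.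

Step 4
Reactants: 7 3-(4-bromophenoxy)-[1,1'-biphenyl]-2,2'-diol
Product: 8 5,5'-dibromo-3-(4-bromophenoxy)-[1,1'-biphenyl]-2,2'-diol
Conditions: NBS (2.05 equiv), MeCN, −20 to 0 °C, dark
Reagents that add atoms: N-bromosuccinimide (NBS), O=C1CCC(=O)N1Br
Why: Electrophilic aromatic bromination directed by the free hydroxyls, where ring B has only its para carbon (C5) open because both ortho carbons are substituted, ring C is attacked para (C5') in the polar solvent, and ring A is deactivated by the bromine it already carries.

Step 5
Reactants: 8 5,5'-dibromo-3-(4-bromophenoxy)-[1,1'-biphenyl]-2,2'-diol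
Product: 9 5,5'-dibromo-3-(4-bromophenoxy)-2,2'-bis(methoxymethoxy)-1,1'-biphenyl
Conditions: NaH (2.5 equiv), MOMCl (2.5 equiv), DMF, 0 °C to rt
Reagents that add atoms: chloromethyl methyl ether (MOMCl), COCCl
Why: Williamson-type O-alkylation of both sodium phenoxides by the highly reactive α-chloro ether, which should also reach the flanked ring B oxygen and leaves the three aryl bromides untouched.

Step 6
Reactants: 9 5,5'-dibromo-3-(4-bromophenoxy)-2,2'-bis(methoxymethoxy)-1,1'-biphenyl; 10 allylboronic acid pinacol ester
Product: 11 5,5'-diallyl-3-(4-allylphenoxy)-2,2'-bis(methoxymethoxy)-1,1'-biphenyl (isodunnianol bis(methoxymethyl) ether)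
Conditions: PdCl2(dppf)·CH2Cl2 (10 mol %), CsF (9 equiv), 10 (5 equiv), degassed THF, 70 °C
Reagents that add atoms: none
Why: Suzuki–Miyaura allyl–aryl cross-coupling run three times on one molecule: zerovalent palladium formed from PdCl2(dppf) inserts into each C–Br bond, fluoride converts boronate 10 into a fluoroborate that hands its allyl group to palladium, and reductive elimination from the allyl(aryl)palladium species forms each aryl–CH2 bond. The closest known reaction type is the CsF-promoted coupling of aryl bromides with allylboronic acid pinacol ester to give allylarenes. No ring is closed and no stereocentre is formed, and because the allyl group is unsubstituted, transfer through its α or γ carbon gives the same product. The selectivity needed is complete threefold coupling without protodebromination and without migration of the terminal double bonds into conjugation; all three bromides of 9 (C4 of ring A, C5 of ring B, C5' of ring C) are flanked by two ring hydrogens, so none is sterically retarded, and excess boronate should drive the third coupling. The wide bite angle of dppf speeds reductive elimination relative to palladium hydride formation, and CsF is too weak a base to isomerise the allylarenes. The methoxymethyl ethers prevent formation of electron-rich phenoxides that would slow oxidative addition, and they are stable to fluoride.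

Step 7
Reactants: 11 5,5'-diallyl-3-(4-allylphenoxy)-2,2'-bis(methoxymethoxy)-1,1'-biphenyl
Product: 12 isodunnianol (5,5'-diallyl-3-(4-allylphenoxy)-[1,1'-biphenyl]-2,2'-diol)
Conditions: HCl (2 M in MeOH), THF, 40 °C
Reagents that add atoms: none
Why: Acid-catalysed transacetalisation of both methoxymethyl ethers to methanol, under dilute Brønsted acid at mild temperature that should neither isomerise nor hydroalkoxylate the terminal allyl groups.

Compound list
1 | 2-bromo-6-fluorobenzaldehyde | O=Cc1c(F)cccc1Br | starting material
2 | 2-(methoxymethoxy)phenylboronic acid | COCOc1ccccc1B(O)O | starting material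
3 | 3-fluoro-2'-(methoxymethoxy)-[1,1'-biphenyl]-2-carbaldehyde | O=Cc1c(F)cccc1-c1ccccc1OCOC | intermediate
4 | 4-bromophenol | Oc1ccc(Br)cc1 | starting material
5 | 3-(4-bromophenoxy)-2'-(methoxymethoxy)-[1,1'-biphenyl]-2-carbaldehyde | O=Cc1c(Oc2ccc(Br)cc2)cccc1-c1ccccc1OCOC | intermediate
6 | 3-(4-bromophenoxy)-2'-(methoxymethoxy)-[1,1'-biphenyl]-2-yl formate (aryl formate, not isolated) | O=COc1c(Oc2ccc(Br)cc2)cccc1-c1ccccc1OCOC | intermediate
7 | 3-(4-bromophenoxy)-[1,1'-biphenyl]-2,2'-diol | Oc1ccccc1-c1cccc(Oc2ccc(Br)cc2)c1O | intermediate
8 | 5,5'-dibromo-3-(4-bromophenoxy)-[1,1'-biphenyl]-2,2'-diol | Oc1ccc(Br)cc1-c1cc(Br)cc(Oc2ccc(Br)cc2)c1O | intermediate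
9 | 5,5'-dibromo-3-(4-bromophenoxy)-2,2'-bis(methoxymethoxy)-1,1'-biphenyl | COCOc1ccc(Br)cc1-c1cc(Br)cc(Oc2ccc(Br)cc2)c1OCOC | intermediate
10 | allylboronic acid pinacol ester (2-allyl-4,4,5,5-tetramethyl-1,3,2-dioxaborolane) | C=CCB1OC(C)(C)C(C)(C)O1 | starting material
11 | 5,5'-diallyl-3-(4-allylphenoxy)-2,2'-bis(methoxymethoxy)-1,1'-biphenyl | COCOc1ccc(CC=C)cc1-c1cc(CC=C)cc(Oc2ccc(CC=C)cc2)c1OCOC | intermediate
12 | isodunnianol (5,5'-diallyl-3-(4-allylphenoxy)-[1,1'-biphenyl]-2,2'-diol) | C=CCc1ccc(Oc2cc(CC=C)cc(-c3cc(CC=C)ccc3O)c2O)cc1 | target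

Total step count: 7 steps.
Longest linear sequence: 7 steps (1 to 12).

Steps most likely to fail

Step 6. The third coupling may stall, leaving partly allylated bromides that are hard to separate, and protodebromination or palladium hydride-mediated migration of the double bonds into conjugation may compete. The fallback reverses the polarity of the partners and sets out from 9. Threefold Miyaura borylation with bis(pinacolato)diboron (PdCl2(dppf), KOAc, dioxane, 90 °C) should give 2,2'-bis(methoxymethoxy)-5,5'-bis(pinacolboryl)-3-[4-(pinacolboryl)phenoxy]-1,1'-biphenyl F1. This tris(boronate) would then be coupled with allyl bromide (Pd(PPh3)4, K2CO3, THF/H2O, 60 °C) through a π-allylpalladium intermediate, rejoining the route at 11.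

Step 4. Attack ortho to the ring C hydroxyl (C3') may compete with para attack, and over-bromination may occur once both para positions are filled. The fallback brominates ring C while it is still an aryl ether and sets out from 5. One equivalent of NBS in MeCN at rt should brominate the only activated ring, para to the methoxymethoxy group, to give 5'-bromo-3-(4-bromophenoxy)-2'-(methoxymethoxy)-[1,1'-biphenyl]-2-carbaldehyde F2. The oxidation and methanolysis of step 3 would then lead through 5'-bromo-3-(4-bromophenoxy)-2'-(methoxymethoxy)-[1,1'-biphenyl]-2-yl formate F3 to 5'-bromo-3-(4-bromophenoxy)-[1,1'-biphenyl]-2,2'-diol F4. One further equivalent of NBS (MeCN, −20 °C) should attack ring B at C5, the only open para position of a ring not yet deactivated by bromine, rejoining the route at 8.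

Step 3. Hydride instead of aryl migration in the peracid adduct would give the benzoic acid, and peracid addition to the doubly ortho-substituted aldehyde may be slow. The fallback brings the ring B oxygen in ready-made, forms the diaryl ether by copper-mediated oxidative coupling, and sets out from 2. Suzuki–Miyaura coupling of 2 with commercial 3-bromo-2-methoxyphenol (COc1c(O)cccc1Br; Pd(PPh3)4, Na2CO3, DME/H2O, 85 °C) should give 2-methoxy-2'-(methoxymethoxy)-[1,1'-biphenyl]-3-ol F5. Chan–Lam coupling with 4-bromophenylboronic acid (OB(O)c1ccc(Br)cc1; Cu(OAc)2, pyridine, 4 Å molecular sieves, CH2Cl2, air, rt) should give 3-(4-bromophenoxy)-2-methoxy-2'-(methoxymethoxy)-1,1'-biphenyl F6 with the C–Br bond intact. BBr3 (CH2Cl2, −78 to 0 °C, MeOH quench) would cleave the methyl and methoxymethyl ethers together, rejoining the route at 7.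

Further compounds
F1 | step 6 | 2,2'-bis(methoxymethoxy)-5,5'-bis(4,4,5,5-tetramethyl-1,3,2-dioxaborolan-2-yl)-3-[4-(4,4,5,5-tetramethyl-1,3,2-dioxaborolan-2-yl)phenoxy]-1,1'-biphenyl | COCOc1ccc(B2OC(C)(C)C(C)(C)O2)cc1-c1cc(B2OC(C)(C)C(C)(C)O2)cc(Oc2ccc(B3OC(C)(C)C(C)(C)O3)cc2)c1OCOC
F2 | step 4 | 5'-bromo-3-(4-bromophenoxy)-2'-(methoxymethoxy)-[1,1'-biphenyl]-2-carbaldehyde | O=Cc1c(Oc2ccc(Br)cc2)cccc1-c1cc(Br)ccc1OCOC
F3 | step 4 | 5'-bromo-3-(4-bromophenoxy)-2'-(methoxymethoxy)-[1,1'-biphenyl]-2-yl formate | O=COc1c(Oc2ccc(Br)cc2)cccc1-c1cc(Br)ccc1OCOC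
F4 | step 4 | 5'-bromo-3-(4-bromophenoxy)-[1,1'-biphenyl]-2,2'-diol | Oc1ccc(Br)cc1-c1cccc(Oc2ccc(Br)cc2)c1O
F5 | step 3 | 2-methoxy-2'-(methoxymethoxy)-[1,1'-biphenyl]-3-ol | COCOc1ccccc1-c1cccc(O)c1OC
F6 | step 3 | 3-(4-bromophenoxy)-2-methoxy-2'-(methoxymethoxy)-1,1'-biphenyl | COCOc1ccccc1-c1cccc(Oc2ccc(Br)cc2)c1OC
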